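## Structural features

The target is a monocyclic diterpenoid on an eleven-membered carbocycle, numbered here C1 (quaternary; methyl and 4-methylpent-3-enyl), C2=C3 (cis), C4 (secondary carbinol, esterified with 3-methylbut-2-enoic acid), C5 (tertiary carbinol with methyl), C6=C7 (cis), C8 (ketone), C9=C10 (C9 bears CH2OH; C8 and C11 cis, 9Z) and C11 (CH2, bonded to C1). All three ring double bonds are cis within the ring, and C6=C7–C8(=O)–C9=C10 is a cross-conjugated dienone. There are three stereocentres: C4 (R) and C5 (S) are adjacent, with both C–O bonds on the same ring face (erythro). The all-carbon quaternary C1 (S) is separated from them by the cis C2=C3 bond, so simple acyclic induction cannot relay it from the C4/C5 pair. Fragile groups are the dienone (Michael acceptor, acid-sensitive), the cis-4-hydroxy-enone C5(OH)–C6=C7–C8=O (ring–chain tautomerism to a C5–O–C8 hemiketal, retro-aldol cleavage of C4–C5 under base), the allylic unsaturated ester at C4 and the trisubstituted side-chain alkene. The real difficulty is the medium ring with three cis alkenes and the dienone, together with the C4/C5 pair beside it. The key step (step 13) exploits that C5, C6, C7, C8 and the oxygen on C5 form, with C8 as a lactone carbonyl, a 5-methylfuran-2(5H)-one ring (the lactone ring) in which the cis C6=C7 geometry is locked: a C9 alkenyl anion attacks that lactone carbonyl, so the five-membered lactone is exchanged for the eleven-membered carbocycle.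

## Logic of the disconnections

29 to 28: the O–Si bond of the C9 hydroxymethyl group is cut. The primary hydroxyl must stay masked until the C4 ester is in place, since it would otherwise be acylated first. The forward step is a buffered fluoride cleavage that the dienone and the ester must survive.

28 to 26 and 27: the acyl C–O bond at C4 is cut (and, one step further back, the C4 O–Si bond of 25). The unsaturated ester cannot pass through the organolithium ring closure, so it is added afterwards. The forward acylation must pick the secondary C4 hydroxyl over the tertiary C5 hydroxyl.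

25 to 22 (key disconnection): the ring bond C8–C9 is cut and C8 is reconnected to the oxygen on C5 as a lactone. In one sentence: the carbocycle is closed by a C9 alkenyllithium that opens the C5-quaternary lactone of 22 at its carbonyl carbon. This removes the medium ring, the dienone and the free cis-hydroxy-enone in one operation with no redox adjustment; the precursor is an acyclic chain hung on a stable five-membered lactone. The forward step must achieve halogen–metal exchange before carbonyl attack, 1,2-addition, and ring closure ahead of intermolecular reaction.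

22 to 14: the C9=C10 bond and the C9–I bond are cut, back to the vinyl group on C1 (through 21, 20, 19 and 16). The iodo-allyl unit is built late from the one terminal alkene, so no halide is present during the earlier organometallic and hydrogenation steps. The forward steps need a hydroboration selective for the monosubstituted alkene and an α-iodination selective for the enal over the lactone.

14 to 12 (through 13): the cis C2=C3 alkene is traced to an alkyne and the C4 hydroxyl is freed. The alkyne is what the two C–C bond-forming steps before it deliver, and its semi-hydrogenation fixes the cis geometry next to the quaternary carbon. The forward step must leave the vinyl group intact.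

12 to 8 and 10: the C4–C5 bond is cut. A vinylogous aldol addition of the furan 10 to the ynal 8 forms this bond, sets C4 and C5 together, and brings in C5–C8 with the C6=C7 geometry locked in a ring and C8 at the acyl oxidation level. The forward step needs attack through the methyl-bearing γ-carbon of the furan and catalyst control of both faces, independent of the remote C1.

10 to 9: the O–Si bond is cut; the silyloxyfuran is the dienolate equivalent of the commercial lactone.

8 to 5: the C3–C4 bond is cut (formylation of the acetylide after loss of silicon). It adds the one carbon that becomes C4.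

5 to 2 and 3 (through 4): the C1–C2 bond is cut. An SN2' allylic substitution creates the quaternary C1 from an achiral terpene phosphate; the alkynyl group supplies C2 and C3 and the resulting vinyl group supplies C11 and C10. The forward step needs γ-selectivity and catalyst-controlled facial selectivity.

2 to 1: the P–O bond is cut; activation of the commercial allylic alcohol.

## Other disconnections considered

Alternative 1: cut C2=C3 (the first idea that comes to mind). The forward key step would be ring-closing olefin metathesis of the acyclic tetraene A1 with RuCl2(=CHPh)(PCy3)(H2IMes) to give 28. Both reacting vinyl groups are hindered: one sits on the quaternary C1, the other next to the acyloxy carbon C4 and the quaternary C5. The C1 vinyl group can instead close a five-membered ring onto the side-chain alkene. Nothing in an eleven-membered ring enforces the cis geometry. A1 would also still need the C4/C5 pair and the free cis-hydroxy-enone to be made separately, so the ring closure removes none of the real difficulty.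

Alternative 2: cut C7–C8 and C8–C9, with C8 coming from carbon monoxide. The forward key step would be a carbonylative Stille macrocyclisation of the alkenyl iodide/cis-alkenylstannane A2 (Pd2(dba)3, AsPh3, CO) to give 28. It is unconventional and would tolerate the ester. However, it deletes C8 from the precursor, so the cis C6=C7 unit and the C4/C5 pair must be built without the lactone that delivers both here. That would need chelation-controlled carbonyl additions and alkyne manipulations, estimated at five or more extra steps. Direct coupling without CO insertion to a ten-membered ring and protodestannylation of the cis-γ-hydroxy alkenylstannane are further liabilities.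

Alternative 3: reconnect C3 to C8. The forward key step would be a Grob fragmentation of the trans-fused bicyclo[5.4.0]undecadiene A3 (C8 tertiary alkoxide, C2 mesylate antiperiplanar to the C3–C8 bond) to give 25. This would form the C8 ketone and the cis C2=C3 alkene stereospecifically, with C4, C5 and the cis C6=C7 set on a six-membered ring. The idea is attractive, but A3 carries six stereocentres, three of which (C2, C3, C8) are destroyed, and three fully substituted carbons in a fused 6–7 system. Its synthesis would be longer than that of the target by the chosen route, and the bis-allylic tertiary alkoxide has competing anionic pathways.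

Key step: step 13

Remark (assumption): 25, 26, 28 and 29 are written as open hydroxy ketones; each may equilibrate with its transannular C5–O–C8 hemiketal, which does not change the route.

## Steps

Step 1
Reactants: 1 geraniol
Product: 2 geranyl diethyl phosphate
Conditions: ClP(O)(OEt)2, pyridine, CH2Cl2, 0 °C → rt
Reagents that add atoms: diethyl chlorophosphate, CCOP(=O)(Cl)OCC
Why: Phosphorylation of the primary allylic alcohol (substitution at phosphorus) installs the leaving group for the allylic substitution; no stereocentre is formed and the E geometry is untouched.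

Step 2
Reactants: 2 geranyl diethyl phosphate; 3 (trimethylsilyl)acetylene
Product: 5 (3S)-3,7-dimethyl-3-[(trimethylsilyl)ethynyl]octa-1,6-diene, via alkynylalane 4 (not isolated)
Conditions: 3, iBu2AlH, Et3N (5 mol %), hexane, 0 °C → rt (gives 4); then 2, CuCl2·2H2O (5 mol %), chiral sulfonate-bearing imidazolinium salt (carbene precursor, 5.5 mol %), THF, −15 °C; aq. HCl work-up
Reagents that add atoms: none
Why: Copper-catalysed enantioselective allylic substitution in the SN2' mode with an alkynylaluminium reagent: the chiral carbene–copper alkynyl species attacks the γ-carbon of 2 anti to the phosphate and creates the quaternary C1 with a terminal vinyl group. The facial sense is set by the ligand, whose enantiomer is chosen for (S)-5; the E geometry of 2 is the second control element. Alkyne 3 is first metallated by iBu2AlH/Et3N (deprotonation rather than hydroalumination) to give 4.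

Step 3
Reactants: 5 (3S)-3,7-dimethyl-3-[(trimethylsilyl)ethynyl]octa-1,6-diene
Product: 8 (4S)-4-ethenyl-4,8-dimethylnon-7-en-2-ynal, via lithium acetylide 6 (not isolated), via hemiaminal alkoxide 7 (not isolated)
Conditions: MeLi·LiBr, THF/Et2O, 0 °C → rt; DMF, −78 → 0 °C; inverse quench into cold 1 M HCl
Reagents that add atoms: N,N-dimethylformamide, CN(C)C=O
Why: Silicon–lithium exchange with MeLi·LiBr gives the acetylide 6, which is formylated by DMF; the hemiaminal alkoxide 7 collapses to the ynal on acidic quench. C1 is not involved.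

Step 4
Reactants: 9 α-angelica lactone
Product: 10 tert-butyldimethyl[(5-methylfuran-2-yl)oxy]silane
Conditions: TBSOTf, Et3N, CH2Cl2, 0 °C
Reagents that add atoms: tert-butyldimethylsilyl trifluoromethanesulfonate, CC(C)(C)[Si](C)(C)OS(=O)(=O)C(F)(F)F
Why: Soft enolisation and O-silylation of the lactone gives the aromatic 2-silyloxyfuran, the dienolate equivalent for the vinylogous Mukaiyama aldol reaction.

Step 5
Reactants: 8 (4S)-4-ethenyl-4,8-dimethylnon-7-en-2-ynal; 10 tert-butyldimethyl[(5-methylfuran-2-yl)oxy]silane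
Product: 12 (5S)-5-[(1R,4S)-4-ethenyl-1-hydroxy-4,8-dimethylnon-7-en-2-yn-1-yl]-5-methylfuran-2(5H)-one, via trichlorosilyl ether 11 (not isolated)
Conditions: SiCl4 (1.1 equiv), chiral 2,2'-binaphthyldiamine-derived bisphosphoramide (5 mol %), iPr2NEt (10 mol %), CH2Cl2, −78 °C; sat. aq. NaHCO3
Reagents that add atoms: none
Why: Catalytic asymmetric vinylogous Mukaiyama aldol reaction: the chiral Lewis base turns SiCl4 into a cationic chiral silicon Lewis acid that activates the non-enolisable ynal, and the furan attacks through its γ-carbon (C5) in an open transition state, forming C4–C5 and the quaternary C5. The catalyst enantiomer is chosen for attack on the Si face of the aldehyde; the anti-selective open transition state should pair it with the Re face of the furan carbon (unlike combination) to give the (1R,5S) erythro adduct, and the remote C1 should not interfere.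

Step 6
Reactants: 12 (5S)-5-[(1R,4S)-4-ethenyl-1-hydroxy-4,8-dimethylnon-7-en-2-yn-1-yl]-5-methylfuran-2(5H)-one
Product: 13 (5S)-5-[(1R,4S)-4-ethenyl-4,8-dimethyl-1-(triethylsilyloxy)non-7-en-2-yn-1-yl]-5-methylfuran-2(5H)-one
Conditions: TESOTf, 2,6-lutidine, CH2Cl2, −78 → 0 °C
Reagents that add atoms: triethylsilyl trifluoromethanesulfonate, CC[Si](CC)(CC)OS(=O)(=O)C(F)(F)F
Why: Silyl ether formation with a silyl triflate and a hindered base protects the hindered secondary C4 hydroxyl for the oxidation and organolithium steps and removes the alkoxide that could start a retro-aldol cleavage.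

Step 7
Reactants: 13 (5S)-5-[(1R,4S)-4-ethenyl-4,8-dimethyl-1-(triethylsilyloxy)non-7-en-2-yn-1-yl]-5-methylfuran-2(5H)-one
Product: 14 (5S)-5-[(1R,2Z,4S)-4-ethenyl-4,8-dimethyl-1-(triethylsilyloxy)nona-2,7-dien-1-yl]-5-methylfuran-2(5H)-one
Conditions: H2 (1 atm), Pd/CaCO3 poisoned with Pb(OAc)2 (Lindlar catalyst), quinoline, EtOAc, rt
Reagents that add atoms: none
Why: Lindlar semi-hydrogenation: syn delivery of hydrogen on the poisoned palladium surface gives the cis C2=C3 alkene; the hindered vinyl group, the trisubstituted alkene and the conjugated lactone should react much more slowly.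

Step 8
Reactants: 14 (5S)-5-[(1R,2Z,4S)-4-ethenyl-4,8-dimethyl-1-(triethylsilyloxy)nona-2,7-dien-1-yl]-5-methylfuran-2(5H)-one
Product: 16 (5S)-5-[(1R,2Z,4S)-4-(2-hydroxyethyl)-4,8-dimethyl-1-(triethylsilyloxy)nona-2,7-dien-1-yl]-5-methylfuran-2(5H)-one, via alkylborane 15 (not isolated)
Conditions: 9-BBN, THF, 0 °C → rt; then aq. NaOAc, 30% H2O2, 0 °C → rt
Reagents that add atoms: hydrogen peroxide, OO
Why: Hydroboration–oxidation: the bulky borane adds anti-Markovnikov and selectively to the monosubstituted vinyl group (the cis-disubstituted, trisubstituted and electron-poor lactone alkenes are far slower). Buffered peroxide oxidation then gives the primary C10 alcohol without opening the lactone.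

Step 9
Reactants: 16 (5S)-5-[(1R,2Z,4S)-4-(2-hydroxyethyl)-4,8-dimethyl-1-(triethylsilyloxy)nona-2,7-dien-1-yl]-5-methylfuran-2(5H)-one; 17 (triphenylphosphoranylidene)acetaldehyde
Product: 19 (5S)-5-[(1R,2Z,4S)-4,8-dimethyl-4-[(2E)-4-oxobut-2-en-1-yl]-1-(triethylsilyloxy)nona-2,7-dien-1-yl]-5-methylfuran-2(5H)-one, via aldehyde 18 (not isolated)
Conditions: Dess–Martin periodinane, CH2Cl2, 0 °C → rt; then 17, rt → 40 °C
Reagents that add atoms: none
Why: Dess–Martin oxidation to aldehyde 18, followed in the same flask by Wittig olefination with the stabilised formyl ylide, which should give the (E)-enal; this makes C9=C10 with the future hydroxymethyl carbon trans to C11.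

Step 10
Reactants: 19 (5S)-5-[(1R,2Z,4S)-4,8-dimethyl-4-[(2E)-4-oxobut-2-en-1-yl]-1-(triethylsilyloxy)nona-2,7-dien-1-yl]-5-methylfuran-2(5H)-one
Product: 20 (5S)-5-[(1R,2Z,4S)-4-[(2Z)-3-iodo-4-oxobut-2-en-1-yl]-4,8-dimethyl-1-(triethylsilyloxy)nona-2,7-dien-1-yl]-5-methylfuran-2(5H)-one
Conditions: I2, pyridine, CH2Cl2, 0 °C → rt, dark
Reagents that add atoms: iodine, II
Why: α-Iodination of the enal by pyridine-mediated conjugate addition, iodination and elimination (Baylis–Hillman-type α-halogenation). The formyl group stays trans to C11, so iodine ends cis to C11 (Z); the less electrophilic lactone should not react.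

Step 11
Reactants: 20 (5S)-5-[(1R,2Z,4S)-4-[(2Z)-3-iodo-4-oxobut-2-en-1-yl]-4,8-dimethyl-1-(triethylsilyloxy)nona-2,7-dien-1-yl]-5-methylfuran-2(5H)-one
Product: 21 (5S)-5-[(1R,2Z,4S)-4-[(2Z)-4-hydroxy-3-iodobut-2-en-1-yl]-4,8-dimethyl-1-(triethylsilyloxy)nona-2,7-dien-1-yl]-5-methylfuran-2(5H)-one
Conditions: NaBH4, CeCl3·7H2O, MeOH, −78 °C
Reagents that add atoms: none
Why: Luche reduction: cerium-assisted 1,2-hydride delivery reduces only the aldehyde; the lactone, the alkenyl iodide and the silyl ether should be untouched at −78 °C.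

Step 12
Reactants: 21 (5S)-5-[(1R,2Z,4S)-4-[(2Z)-4-hydroxy-3-iodobut-2-en-1-yl]-4,8-dimethyl-1-(triethylsilyloxy)nona-2,7-dien-1-yl]-5-methylfuran-2(5H)-one
Product: 22 (5S)-5-[(1R,2Z,4S)-4-[(2Z)-4-(tert-butyldiphenylsilyloxy)-3-iodobut-2-en-1-yl]-4,8-dimethyl-1-(triethylsilyloxy)nona-2,7-dien-1-yl]-5-methylfuran-2(5H)-one
Conditions: TBDPSCl, imidazole, CH2Cl2, 0 °C → rt
Reagents that add atoms: tert-butyl(chloro)diphenylsilane, CC(C)(C)[Si](Cl)(c1ccccc1)c1ccccc1
Why: Silylation of the primary allylic alcohol with a robust silyl group that should survive tBuLi and the later selective cleavage of the C4 triethylsilyl ether.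

Step 13
Reactants: 22 (5S)-5-[(1R,2Z,4S)-4-[(2Z)-4-(tert-butyldiphenylsilyloxy)-3-iodobut-2-en-1-yl]-4,8-dimethyl-1-(triethylsilyloxy)nona-2,7-dien-1-yl]-5-methylfuran-2(5H)-one
Product: 25 (1S,2Z,4R,5S,6Z,9Z)-9-[(tert-butyldiphenylsilyloxy)methyl]-5-hydroxy-1,5-dimethyl-1-(4-methylpent-3-en-1-yl)-4-(triethylsilyloxy)cycloundeca-2,6,9-trien-8-one, via alkenyllithium 23 (not isolated), via lithium lactolate 24 (not isolated)
Conditions: tBuLi (2.1 equiv), THF/Et2O/pentane (4:1:1), 1 mM, −100 → −78 °C; AcOH in THF, −78 °C; pH 7 buffer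
Reagents that add atoms: none
Why: Proposed new method: iodine–lithium exchange at C9 (through the iodine ate complex) is expected to be faster at −100 °C than addition of tBuLi to the lactone and to give the configurationally stable alkenyllithium 23 with retention, lithium cis to C11. The hard alkenyllithium then adds 1,2 to the lactone carbonyl C8 and not to the conjugate position C6, which closes the eleven-membered carbocycle in an 11-exo-trig mode (C8–C9 bond). The tetrahedral lithium lactolate 24 should not collapse at low temperature, so no ketone is exposed to a second addition; acidic quench gives the lactol, which opens to the cis-γ-hydroxy dienone 25. The closest known reaction type is the Parham-type anionic cyclisation (halogen–lithium exchange followed by intramolecular acyl substitution on an ester), combined with the familiar 1,2-addition of alkenyllithiums to such unsaturated γ-lactones; new is its use to close a medium ring. No stereocentre is created: C8 ends as a carbonyl carbon, C1, C4 and C5 are untouched, the C6=C7 geometry is carried over from the lactone ring and the C9=C10 geometry from the alkenyl iodide. The step needs exchange before carbonyl attack (iodide, −100 °C), intramolecular before intermolecular addition (1 mM; three cis double bonds and the quaternary C1 and C5 restrict the tether and hold C9 near C8), and no enolisation or fragmentation. The substrate secures the last point: C5 is fully substituted, so the lactone has no γ-hydrogen to lose, and the C4 oxygen is silylated, so no alkoxide can start a retro-aldol cleavage of C4–C5.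

Step 14
Reactants: 25 (1S,2Z,4R,5S,6Z,9Z)-9-[(tert-butyldiphenylsilyloxy)methyl]-5-hydroxy-1,5-dimethyl-1-(4-methylpent-3-en-1-yl)-4-(triethylsilyloxy)cycloundeca-2,6,9-trien-8-one
Product: 26 (1S,2Z,4R,5S,6Z,9Z)-9-[(tert-butyldiphenylsilyloxy)methyl]-4,5-dihydroxy-1,5-dimethyl-1-(4-methylpent-3-en-1-yl)cycloundeca-2,6,9-trien-8-one
Conditions: HF·pyridine, pyridine, THF, 0 °C
Reagents that add atoms: none
Why: Selective desilylation: the triethylsilyl ether is cleaved by buffered HF·pyridine much faster than the bulky tert-butyldiphenylsilyl ether, which releases only the C4 hydroxyl under conditions mild enough for the dienone.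

Step 15
Reactants: 26 (1S,2Z,4R,5S,6Z,9Z)-9-[(tert-butyldiphenylsilyloxy)methyl]-4,5-dihydroxy-1,5-dimethyl-1-(4-methylpent-3-en-1-yl)cycloundeca-2,6,9-trien-8-one; 27 3-methylbut-2-enoyl chloride
Product: 28 (1S,2Z,4R,5S,6Z,9Z)-9-[(tert-butyldiphenylsilyloxy)methyl]-5-hydroxy-1,5-dimethyl-1-(4-methylpent-3-en-1-yl)-8-oxocycloundeca-2,6,9-trien-4-yl 3-methylbut-2-enoate
Conditions: pyridine, DMAP (10 mol %), CH2Cl2, 0 °C → rt
Reagents that add atoms: none
Why: Acylation (acyl chloride, DMAP catalysis) of the secondary allylic C4 hydroxyl; the tertiary C5 hydroxyl is too hindered to compete, and pyridine rather than a stronger base avoids ketene formation and deconjugation of the acyl group.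

Step 16
Reactants: 28 (1S,2Z,4R,5S,6Z,9Z)-9-[(tert-butyldiphenylsilyloxy)methyl]-5-hydroxy-1,5-dimethyl-1-(4-methylpent-3-en-1-yl)-8-oxocycloundeca-2,6,9-trien-4-yl 3-methylbut-2-enoate
Product: 29 CNP0230506.4, (1S,2Z,4R,5S,6Z,9Z)-5-hydroxy-9-(hydroxymethyl)-1,5-dimethyl-1-(4-methylpent-3-en-1-yl)-8-oxocycloundeca-2,6,9-trien-4-yl 3-methylbut-2-enoate
Conditions: Bu4NF, AcOH (1:1), THF, 0 °C → rt
Reagents that add atoms: none
Why: Fluoride cleavage of the primary silyl ether, buffered with acetic acid to spare the base-sensitive dienone and ester; it unveils the C9 hydroxymethyl group and should give the target.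

## Compound list

1 | geraniol, (2E)-3,7-dimethylocta-2,6-dien-1-ol | CC(C)=CCC/C(C)=C/CO | starting material
2 | geranyl diethyl phosphate | CC(C)=CCC/C(C)=C/COP(=O)(OCC)OCC | intermediate
3 | (trimethylsilyl)acetylene | C#C[Si](C)(C)C | starting material
4 | diisobutyl[(trimethylsilyl)ethynyl]alumane (alkynylalane) | CC(C)C[Al](CC(C)C)C#C[Si](C)(C)C | intermediate
5 | (3S)-3,7-dimethyl-3-[(trimethylsilyl)ethynyl]octa-1,6-diene | CC(C)=CCC[C@](C=C)(C)C#C[Si](C)(C)C | intermediate
6 | lithium acetylide of (3S)-3-ethynyl-3,7-dimethylocta-1,6-diene | CC(C)=CCC[C@](C=C)(C)C#C[Li] | intermediate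
7 | lithium hemiaminal alkoxide from 6 and DMF (mixture at the hemiaminal carbon) | CC(C)=CCC[C@](C=C)(C)C#CC([O-])N(C)C.[Li+] | intermediate
8 | (4S)-4-ethenyl-4,8-dimethylnon-7-en-2-ynal | CC(C)=CCC[C@](C=C)(C)C#CC=O | intermediate
9 | α-angelica lactone, 5-methylfuran-2(3H)-one | CC1=CCC(=O)O1 | starting material
10 | tert-butyldimethyl[(5-methylfuran-2-yl)oxy]silane | Cc1ccc(O[Si](C)(C)C(C)(C)C)o1 | intermediate
11 | trichlorosilyl ether of 12 | CC(C)=CCC[C@](C=C)(C)C#C[C@@H](O[Si](Cl)(Cl)Cl)[C@@]1(C)OC(=O)C=C1 | intermediate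
12 | (5S)-5-[(1R,4S)-4-ethenyl-1-hydroxy-4,8-dimethylnon-7-en-2-yn-1-yl]-5-methylfuran-2(5H)-one | CC(C)=CCC[C@](C=C)(C)C#C[C@@H](O)[C@@]1(C)OC(=O)C=C1 | intermediate
13 | (5S)-5-[(1R,4S)-4-ethenyl-4,8-dimethyl-1-(triethylsilyloxy)non-7-en-2-yn-1-yl]-5-methylfuran-2(5H)-one | CC(C)=CCC[C@](C=C)(C)C#C[C@@H](O[Si](CC)(CC)CC)[C@@]1(C)OC(=O)C=C1 | intermediate
14 | (5S)-5-[(1R,2Z,4S)-4-ethenyl-4,8-dimethyl-1-(triethylsilyloxy)nona-2,7-dien-1-yl]-5-methylfuran-2(5H)-one | CC(C)=CCC[C@](C=C)(C)/C=C\[C@@H](O[Si](CC)(CC)CC)[C@@]1(C)OC(=O)C=C1 | intermediate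
15 | B-alkyl-9-borabicyclo[3.3.1]nonane from 14 (boron on the terminal carbon of the former vinyl group) | CC(C)=CCC[C@](CCB1C2CCCC1CCC2)(C)/C=C\[C@@H](O[Si](CC)(CC)CC)[C@@]1(C)OC(=O)C=C1 | intermediate
16 | (5S)-5-[(1R,2Z,4S)-4-(2-hydroxyethyl)-4,8-dimethyl-1-(triethylsilyloxy)nona-2,7-dien-1-yl]-5-methylfuran-2(5H)-one | CC(C)=CCC[C@](CCO)(C)/C=C\[C@@H](O[Si](CC)(CC)CC)[C@@]1(C)OC(=O)C=C1 | intermediate
17 | (triphenylphosphoranylidene)acetaldehyde | O=CC=P(c1ccccc1)(c1ccccc1)c1ccccc1 | starting material
18 | (5S)-5-[(1R,2Z,4S)-4,8-dimethyl-4-(2-oxoethyl)-1-(triethylsilyloxy)nona-2,7-dien-1-yl]-5-methylfuran-2(5H)-one | CC(C)=CCC[C@](CC=O)(C)/C=C\[C@@H](O[Si](CC)(CC)CC)[C@@]1(C)OC(=O)C=C1 | intermediate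
19 | (5S)-5-[(1R,2Z,4S)-4,8-dimethyl-4-[(2E)-4-oxobut-2-en-1-yl]-1-(triethylsilyloxy)nona-2,7-dien-1-yl]-5-methylfuran-2(5H)-one | CC(C)=CCC[C@](C/C=C/C=O)(C)/C=C\[C@@H](O[Si](CC)(CC)CC)[C@@]1(C)OC(=O)C=C1 | intermediate
20 | (5S)-5-[(1R,2Z,4S)-4-[(2Z)-3-iodo-4-oxobut-2-en-1-yl]-4,8-dimethyl-1-(triethylsilyloxy)nona-2,7-dien-1-yl]-5-methylfuran-2(5H)-one | CC(C)=CCC[C@](C/C=C(I)/C=O)(C)/C=C\[C@@H](O[Si](CC)(CC)CC)[C@@]1(C)OC(=O)C=C1 | intermediate
21 | (5S)-5-[(1R,2Z,4S)-4-[(2Z)-4-hydroxy-3-iodobut-2-en-1-yl]-4,8-dimethyl-1-(triethylsilyloxy)nona-2,7-dien-1-yl]-5-methylfuran-2(5H)-one | CC(C)=CCC[C@](C/C=C(I)/CO)(C)/C=C\[C@@H](O[Si](CC)(CC)CC)[C@@]1(C)OC(=O)C=C1 | intermediate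
22 | (5S)-5-[(1R,2Z,4S)-4-[(2Z)-4-(tert-butyldiphenylsilyloxy)-3-iodobut-2-en-1-yl]-4,8-dimethyl-1-(triethylsilyloxy)nona-2,7-dien-1-yl]-5-methylfuran-2(5H)-one | CC(C)=CCC[C@](C/C=C(I)/CO[Si](c1ccccc1)(c1ccccc1)C(C)(C)C)(C)/C=C\[C@@H](O[Si](CC)(CC)CC)[C@@]1(C)OC(=O)C=C1 | intermediate
23 | alkenyllithium from 22 (lithium in place of iodine at C9, cis to C11) | CC(C)=CCC[C@](C/C=C([Li])/CO[Si](c1ccccc1)(c1ccccc1)C(C)(C)C)(C)/C=C\[C@@H](O[Si](CC)(CC)CC)[C@@]1(C)OC(=O)C=C1 | intermediate
24 | lithium lactolate (lithium alkoxide of the transannular C5–O–C8 hemiketal of 25) | CC(C)=CCC[C@]1(C)/C=C\[C@@H](O[Si](CC)(CC)CC)[C@@]2(C)O[C@]([O-])(C=C2)/C(CO[Si](c3ccccc3)(c3ccccc3)C(C)(C)C)=C\C1.[Li+] | intermediate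
25 | (1S,2Z,4R,5S,6Z,9Z)-9-[(tert-butyldiphenylsilyloxy)methyl]-5-hydroxy-1,5-dimethyl-1-(4-methylpent-3-en-1-yl)-4-(triethylsilyloxy)cycloundeca-2,6,9-trien-8-one (ring numbering of the first section) | CC(C)=CCC[C@]1(C)/C=C\[C@@H](O[Si](CC)(CC)CC)[C@@](C)(O)/C=C\C(=O)/C(CO[Si](c2ccccc2)(c2ccccc2)C(C)(C)C)=C\C1 | intermediate
26 | (1S,2Z,4R,5S,6Z,9Z)-9-[(tert-butyldiphenylsilyloxy)methyl]-4,5-dihydroxy-1,5-dimethyl-1-(4-methylpent-3-en-1-yl)cycloundeca-2,6,9-trien-8-one | CC(C)=CCC[C@]1(C)/C=C\[C@@H](O)[C@@](C)(O)/C=C\C(=O)/C(CO[Si](c2ccccc2)(c2ccccc2)C(C)(C)C)=C\C1 | intermediate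
27 | 3-methylbut-2-enoyl chloride | CC(C)=CC(=O)Cl | starting material
28 | (1S,2Z,4R,5S,6Z,9Z)-9-[(tert-butyldiphenylsilyloxy)methyl]-5-hydroxy-1,5-dimethyl-1-(4-methylpent-3-en-1-yl)-8-oxocycloundeca-2,6,9-trien-4-yl 3-methylbut-2-enoate | CC(C)=CCC[C@]1(C)/C=C\[C@@H](OC(=O)C=C(C)C)[C@@](C)(O)/C=C\C(=O)/C(CO[Si](c2ccccc2)(c2ccccc2)C(C)(C)C)=C\C1 | intermediate
29 | CNP0230506.4, (1S,2Z,4R,5S,6Z,9Z)-5-hydroxy-9-(hydroxymethyl)-1,5-dimethyl-1-(4-methylpent-3-en-1-yl)-8-oxocycloundeca-2,6,9-trien-4-yl 3-methylbut-2-enoate | CC(C)=CCC[C@]1(C)/C=C\[C@@H](OC(=O)C=C(C)C)[C@@](C)(O)/C=C\C(=O)/C(CO)=C\C1 | target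

## Step count and least certain steps

Total step count: 16. Longest linear sequence: 15 steps (steps 1–3 and 5–16, from 1); step 4 is a one-step side branch.

Step 13 (key step, proposed new method). The most likely failure is loss of the alkenyllithium before it can close the ring. At 1 mM it can be protonated by traces of proton sources, tBuLi can attack the lactone before the exchange, or intermolecular addition can win if the bridged lactolate transition state is strained. The fallback uses known chemistry and runs from 22 back to 25. Compound 22 is reduced with iBu2AlH (CH2Cl2, −78 °C) to the lactol F1, which equilibrates with its open cis-hydroxy enal. A Nozaki–Hiyama–Kishi cyclisation (CrCl2, NiCl2 catalyst, DMSO/THF, 2 mM) then closes C8–C9 from that open form, without a bridged intermediate, to the macrocyclic bis-allylic alcohol F2 as C8 epimers. Oxidation of the only secondary hydroxyl with Dess–Martin periodinane returns to 25.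

Step 5. The most likely failure is poor simple diastereoselection, because the open transition state may not distinguish the two aldehyde faces relative to the methyl-bearing furan carbon well; partial attack through the α-carbon of the furan is a second possibility. The fallback runs from 8 and 10 to 12 and no longer sets C4 in the aldol. The aldol mixture of 12 and its C4 epimer F3 is oxidised (Dess–Martin periodinane) to the single ynone F4. C4 is then set by reagent control in an asymmetric transfer hydrogenation of the alkynyl ketone with RuCl(p-cymene)[(S,S)-TsDPEN] or its enantiomer (HCO2H/Et3N), chosen for the (1R) alcohol 12.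

Step 2. The most likely failure is erosion of enantioselectivity with a purely aliphatic allylic phosphate, or competing direct (SN2) substitution at the primary carbon. The fallback runs from 1 to 5 and replaces catalytic substitution by a stereospecific epoxide opening. Sharpless epoxidation of 1 (Ti(OiPr)4, D-(−)-diethyl tartrate, tBuOOH, −20 °C) gives (2R,3R)-2,3-epoxygeraniol F5. The alkynylalane 4 opens it at the tertiary carbon with inversion to the diol F6. Deoxygenation of the 1,2-diol to the alkene (PPh3, I2, imidazole, toluene, 80 °C) gives 5.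

Step 10. The most likely failure is unselective or incomplete α-iodination: competing iodination of the lactone, iodine addition chemistry at the trisubstituted alkene, or an E/Z mixture. The fallback runs from 18 to 23 and brings the halogen in with the carbon instead of by enal halogenation. Aldehyde 18 is isolated and converted (CBr4, PPh3, CH2Cl2) to the 1,1-dibromoalkene F7. A trans-selective Stille coupling (Pd2(dba)3, tri(2-furyl)phosphine, Bu3SnCH2OH) gives the (Z)-2-bromoallylic alcohol F8. Silylation (TBDPSCl, imidazole) gives the bromide F9, whose bromine–lithium exchange (tBuLi, −100 °C) joins step 13 at the alkenyllithium 23.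

## Further compounds

F1 | step 13 | lactol of 22, (5S)-5-[(1R,2Z,4S)-4-[(2Z)-4-(tert-butyldiphenylsilyloxy)-3-iodobut-2-en-1-yl]-4,8-dimethyl-1-(triethylsilyloxy)nona-2,7-dien-1-yl]-5-methyl-2,5-dihydrofuran-2-ol (both anomers) | CC(C)=CCC[C@](C/C=C(I)/CO[Si](c1ccccc1)(c1ccccc1)C(C)(C)C)(C)/C=C\[C@@H](O[Si](CC)(CC)CC)[C@@]1(C)OC(O)C=C1
F2 | step 13 | (1S,2Z,4R,5S,6Z,9Z)-9-[(tert-butyldiphenylsilyloxy)methyl]-1,5-dimethyl-1-(4-methylpent-3-en-1-yl)-4-(triethylsilyloxy)cycloundeca-2,6,9-triene-5,8-diol (C8 epimers) | CC(C)=CCC[C@]1(C)/C=C\[C@@H](O[Si](CC)(CC)CC)[C@@](C)(O)/C=C\C(O)/C(CO[Si](c2ccccc2)(c2ccccc2)C(C)(C)C)=C\C1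
F3 | step 5 | (5S)-5-[(1S,4S)-4-ethenyl-1-hydroxy-4,8-dimethylnon-7-en-2-yn-1-yl]-5-methylfuran-2(5H)-one (C4 epimer of 12) | CC(C)=CCC[C@](C=C)(C)C#C[C@H](O)[C@@]1(C)OC(=O)C=C1
F4 | step 5 | (5S)-5-[(4S)-4-ethenyl-4,8-dimethylnon-7-en-2-ynoyl]-5-methylfuran-2(5H)-one | CC(C)=CCC[C@](C=C)(C)C#CC(=O)[C@@]1(C)OC(=O)C=C1
F5 | step 2 | (2R,3R)-2,3-epoxygeraniol | CC(C)=CCC[C@@]1(C)O[C@@H]1CO
F6 | step 2 | (2S,3R)-3-methyl-3-(4-methylpent-3-en-1-yl)-5-(trimethylsilyl)pent-4-yne-1,2-diol | CC(C)=CCC[C@]([C@H](O)CO)(C)C#C[Si](C)(C)C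
F7 | step 10 | (5S)-5-[(1R,2Z,4S)-4-(3,3-dibromoprop-2-en-1-yl)-4,8-dimethyl-1-(triethylsilyloxy)nona-2,7-dien-1-yl]-5-methylfuran-2(5H)-one | CC(C)=CCC[C@](CC=C(Br)Br)(C)/C=C\[C@@H](O[Si](CC)(CC)CC)[C@@]1(C)OC(=O)C=C1
F8 | step 10 | (5S)-5-[(1R,2Z,4S)-4-[(2Z)-3-bromo-4-hydroxybut-2-en-1-yl]-4,8-dimethyl-1-(triethylsilyloxy)nona-2,7-dien-1-yl]-5-methylfuran-2(5H)-one | CC(C)=CCC[C@](C/C=C(Br)/CO)(C)/C=C\[C@@H](O[Si](CC)(CC)CC)[C@@]1(C)OC(=O)C=C1
F9 | step 10 | (5S)-5-[(1R,2Z,4S)-4-[(2Z)-3-bromo-4-(tert-butyldiphenylsilyloxy)but-2-en-1-yl]-4,8-dimethyl-1-(triethylsilyloxy)nona-2,7-dien-1-yl]-5-methylfuran-2(5H)-one | CC(C)=CCC[C@](C/C=C(Br)/CO[Si](c1ccccc1)(c1ccccc1)C(C)(C)C)(C)/C=C\[C@@H](O[Si](CC)(CC)CC)[C@@]1(C)OC(=O)C=C1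
A1 | alternative 1 | acyclic metathesis precursor, (3R,4S,5Z,8Z,11S)-8-[(tert-butyldiphenylsilyloxy)methyl]-11-ethenyl-4-hydroxy-4,11,15-trimethyl-7-oxohexadeca-1,5,8,14-tetraen-3-yl 3-methylbut-2-enoate | C=C[C@@H](OC(=O)C=C(C)C)[C@@](C)(O)/C=C\C(=O)/C(CO[Si](c1ccccc1)(c1ccccc1)C(C)(C)C)=C\C[C@](C)(CCC=C(C)C)C=C
A2 | alternative 2 | acyclic C9 alkenyl iodide with a cis-alkenylstannane at C7 (C1 S, C4 R, C5 S; C4 3-methylbut-2-enoate, C5 hydroxyl, C9 CH2O-tert-butyldiphenylsilyl) | CC(C)=CCC[C@](C/C=C(I)/CO[Si](c1ccccc1)(c1ccccc1)C(C)(C)C)(C)/C=C\[C@@H](OC(=O)C=C(C)C)[C@@](C)(O)/C=C\[Sn](CCCC)(CCCC)CCCC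
A3 | alternative 3 | trans-fused bicyclo[5.4.0]undeca-diene with C3–C8 bond: C8 tertiary alcohol, C2 mesylate, C4 triethylsilyl ether, C5 hydroxyl, C9 CH2O-tert-butyldiphenylsilyl | CC(C)=CCC[C@]1(C)[C@H](OS(C)(=O)=O)[C@@H]2[C@@H](O[Si](CC)(CC)CC)[C@@](C)(O)C=C[C@@]2(O)C(CO[Si](c3ccccc3)(c3ccccc3)C(C)(C)C)=CC1
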